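The earlier runs and the new flask stem from a simulated flask with constants of no real substance.

In the winter flask, the left-handed substrate goes faster than the right-handed: after 4.00 min, 23 % of the two together is left of it against 43 %, from equal charges.

| setting | winter | summer | flask |
|---|---|---|---|
| left-handed substrate | 0.20 M | 0.20 M | 0.20 M |
| right-handed substrate | 0.20 M | 0.20 M | 0.20 M |
| coupling partner | 0.50 M | 0.75 M | 0.500 M |
| remark | the very flask that is asked about, followed so far | run made earlier |  |
| time |  |  | 2.5 h |

| run | time / min | left-handed substrate / % | right-handed substrate / % |
|---|---|---|---|
| winter | 4.00 | 23 | 43 |
| winter | 10.0 | 19 | 30 |
| winter | 20.0 | 15 | 22 |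
| winter | 30.0 | 13 | 19 |
| summer | 12.0 | 10 | 26 |
| summer | 40.0 | 9 | 9 |
| summer | 60.0 | 6 | 8 |
| summer | 120 | 8 | 8 |

(each reading ± 1.5 percentage points)

- coupling partner is single-handed; left-handed substrate and right-handed substrate are mirror images of each other, charged as a racemate, each of them at the stated concentration
- the analysis behind the earlier runs scatters by 1.5 percentage points, standard deviation
- an excess is the difference of the two amounts in percent of their sum
- an excess is below zero if the other one leads
- the handed part of coupling partner does not stay in what it makes, so the products of the two hands are mirror images too

* part of the left-handed substrate and right-handed substrate charged together that has reacted at 2.5 h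
* excess of left-handed product over right-handed product in the product at 2.5 h
* excess of right-handed substrate over left-handed substrate among what is left of the two at 2.5 h

Each hand starts as half of the total, so at that reading the left-handed substrate keeps 46.0 % of its own charge and the right-handed 86.0 %. The logarithm of the first fraction over that of the second gives 5.15: this reading is the selectivity factor, the rate-constant ratio of the two hands if they do not interconvert.

But the gap between the hands closes in this flask, from 20 percentage points to 6 points by 30.0 min. We take that as the substrates interconverting, with the drift running from the leading right-handed form into the left-handed, which makes the reading low. With the hands equal, product forms with an excess of s less one over s plus one, here 67.5 %. We therefore commit to eP above that, eS near zero and c above the 68.0 % of the last reading.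

The forecast gave c 74 %, eP 0.3 % and eS 0.8 %, holding that “the final state is racemic and early selectivity erodes”.

The flask gives c 72.1 %, eP 79.6 % and eS 0 %.

    coupling partner + right-handed substrate → right-handed product (k = 7.80 × 10⁻⁴ /M/s)
    coupling partner + left-handed substrate → left-handed product (k = 0.0110 /M/s)
    left-handed substrate ⇌ right-handed substrate (k = 0.00120 /s)
    coupling partner → decomposed reagent (k = 5.00 × 10⁻⁴ /s)
    2 coupling partner → self-condensation product (k = 6.80 × 10⁻⁴ /M/s)

This flask ends with coupling partner, the limiting reagent, at 0 % of its charge and each substrate at 28 % of its own charge; its excess stands above our 67.5 %. For the neighbour flask with 1.2 M of coupling partner, the same s gives the same lower mark of 67.5 %. That flask reaches c 94.1 %, with left-handed product 79.8 % and right-handed product 14.3 %, and its excess is 69.7 %, above the mark.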